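**Retrosynthetic overview**

- Target 31 comes from the bicyclic 8-O-(4-methoxybenzyl) 9-hydroxy 3-ketone 26 by ketone reduction, double acylation with hex-2-ynoic acid, semihydrogenation and removal of the O8 ether. The strategy rests on one feature of 26: O9, the trans C10–H, the axial C5 methyl and the C4 methyl next to O3 are the anti-addition pattern of a C9 carbonyl carbon and an enol carbon C4 across an (E)-C5=C10 alkene.
- 26 comes from the open-chain α-alkoxy aldehyde 25, which carries the (E)-alkene and a (Z)-enol silane. One SnCl4 cascade forms C9–C10 and closes ring B (C5–C10) first, then forms C4–C5 and closes ring A (C1–C5, C10).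
- 25 comes from vinyl ketone 22 by 1,4-hydrosilylation, reductive opening of an 8,9-O-(4-methoxybenzylidene) acetal and oxidation at C9. 22 comes from allylic bromide 18, N-methoxy-N-methylacetamide and vinylmagnesium bromide.
- 18 comes from an Evans syn-aldol (C7–C8 bond, both stereocentres) between a geraniol-derived (E)-4-methylhex-4-enoyl imide and (tert-butyldimethylsilyloxy)acetaldehyde; the imide carbonyl becomes the isopropenyl group.

Key step: step 17

Assumption: eremophilane numbering (ring A = C1–C5 and C10, ring B = C5–C10, isopropenyl on C7) and CIP descriptors in that numbering are used for all compounds, open-chain ones included; acetals 14–18 and 21–23 are carried as the mixture of both epimers at the acetal carbon, and epoxide 3 is racemic.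

**Step 1**
Reactants: 1 geraniol
Product: 2 geranyl tert-butyldiphenylsilyl ether
Conditions: TBDPSCl, imidazole, DMF, 0 °C → rt
Reagents that add atoms: tert-butyl(chloro)diphenylsilane, CC(C)(C)[Si](Cl)(c1ccccc1)c1ccccc1
Why: Imidazole-promoted O-silylation of the primary allylic alcohol should give an ether that survives the periodate cleavage, the boron aldol and both Grignard steps and is the only fluoride-labile group left when C1 is freed in step 10.

**Step 2**
Reactants: 2 geranyl tert-butyldiphenylsilyl ether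
Product: 4 (4E)-6-(tert-butyldiphenylsilyloxy)-4-methylhex-4-enal, via 6,7-epoxide 3 (not isolated)
Conditions: mCPBA, NaHCO3, CH2Cl2, −20 → 0 °C; crude 3, H5IO6, THF–H2O, 0 °C
Reagents that add atoms: 3-chloroperoxybenzoic acid, OOC(=O)c1cccc(Cl)c1
Why: Prilezhaev epoxidation should take the electron-rich 6,7-alkene in preference to the 2,3-alkene, which the allylic oxygen deactivates, and periodic acid then opens the epoxide and cleaves the glycol (Malaprade cleavage) to the aldehyde and acetone without touching the (E)-alkene.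

**Step 3**
Reactants: 4 (4E)-6-(tert-butyldiphenylsilyloxy)-4-methylhex-4-enal
Product: 5 (4E)-6-(tert-butyldiphenylsilyloxy)-4-methylhex-4-enoic acid
Conditions: NaClO2, NaH2PO4, 2-methyl-2-butene, t-BuOH–H2O, rt
Reagents that add atoms: sodium chlorite, [Na+].[O-]Cl=O
Why: Pinnick oxidation converts the aldehyde into the acid under buffered conditions, with 2-methyl-2-butene scavenging hypochlorous acid so that the trisubstituted alkene and the silyl ether stay intact.

**Step 4**
Reactants: 5 (4E)-6-(tert-butyldiphenylsilyloxy)-4-methylhex-4-enoic acid; 6 (R)-4-benzyl-1,3-oxazolidin-2-one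
Product: 8 (R)-4-benzyl-3-[(4E)-6-(tert-butyldiphenylsilyloxy)-4-methylhex-4-enoyl]-1,3-oxazolidin-2-one, via mixed pivalic anhydride 7 (not isolated)
Conditions: PivCl, Et3N, THF, −20 °C; then 6, LiCl, −20 °C → rt
Reagents that add atoms: none
Why: N-Acylation of the oxazolidinone by the mixed pivalic anhydride (LiCl/Et3N variant of the Evans imide synthesis) should occur at the unhindered acyl carbon and needs no strong base.

**Step 5**
Reactants: 8 N-acyl oxazolidinone; 9 (tert-butyldimethylsilyloxy)acetaldehyde
Product: 11 (7R,8R) syn-aldol adduct of 8 and 9, via (Z)-dibutylboron enolate 10 (not isolated)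
Conditions: n-Bu2BOTf, i-Pr2NEt, CH2Cl2, −78 → 0 °C; 9, −78 → 0 °C; pH 7 buffer, MeOH, H2O2, 0 °C
Reagents that add atoms: none
Why: Evans syn-aldol reaction, in which the (Z)-boron enolate reacts through a Zimmerman–Traxler chair with the auxiliary carbonyl turned away, so the (R)-benzyl group shields one enolate face and sets C7 (R) and C8 (R) together as the syn pair that the cyclisation needs.

**Step 6**
Reactants: 11 syn-aldol adduct
Product: 12 (7R,8R) 8-hydroxy 9-TBS-oxy Weinreb amide
Conditions: MeNHOMe·HCl, AlMe3, CH2Cl2, −20 → 0 °C; Rochelle salt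
Reagents that add atoms: N,O-dimethylhydroxylamine hydrochloride, CNOC.Cl
Why: Aluminium amide aminolysis (Weinreb transamidation) of the imide is directed to the exocyclic carbonyl by the aluminium alkoxide of the free C8 hydroxyl, releases the auxiliary and should not epimerise C7.

**Step 7**
Reactants: 12 Weinreb amide
Product: 14 8,9-O-(4-methoxybenzylidene) acetal of the Weinreb amide, via 8,9-diol 13 (not isolated)
Conditions: HF·pyridine, pyridine, THF, 0 °C; crude 13, 4-MeOC6H4CH(OMe)2, PPTS, CH2Cl2, rt
Reagents that add atoms: 4-methoxybenzaldehyde dimethyl acetal, COc1ccc(C(OC)OC)cc1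
Why: Buffered HF·pyridine removes the primary TBS ether much faster than the TBDPS ether and acid-catalysed transacetalisation then ties O8 and O9 into a dioxolane inert to the organometallic steps; the crude diol is used at once to forestall lactonisation onto the amide, and the uncontrolled acetal carbon is of no consequence because step 15 removes it.

**Step 8**
Reactants: 14 acetal Weinreb amide
Product: 15 (7R,8R) C11 methyl ketone
Conditions: MeMgBr, THF, −20 → 0 °C; aq. NH4Cl
Reagents that add atoms: methylmagnesium bromide, C[Mg]Br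
Why: Weinreb ketone synthesis, in which the chelated tetrahedral magnesium adduct stops the addition at the ketone stage and the ketone is set free only on work-up, so C7 should not epimerise.

**Step 9**
Reactants: 15 methyl ketone
Product: 16 (7S,8R) isopropenyl acetal TBDPS ether
Conditions: Cp2TiMe2, toluene–THF, 65 °C, dark
Reagents that add atoms: dimethyltitanocene, C[Ti](C)(C1C=CC=C1)C1C=CC=C1
Why: Petasis methylenation by the non-basic titanium methylidene turns the C11 ketone into the isopropenyl group without enolisation, so neither C7 epimerisation nor β-elimination of O8 should occur.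

**Step 10**
Reactants: 16 isopropenyl acetal TBDPS ether
Product: 17 (7S,8R) C1 allylic alcohol
Conditions: Bu4NF, THF, 0 °C → rt
Reagents that add atoms: none
Why: Fluoride desilylation frees the C1 allylic alcohol, and the acetal and both alkenes are inert to it.

**Step 11**
Reactants: 17 allylic alcohol
Product: 18 (7S,8R) C1 allylic bromide
Conditions: CBr4, PPh3, 2,6-lutidine, CH2Cl2, −20 → 0 °C
Reagents that add atoms: tetrabromomethane, BrC(Br)(Br)Br
Why: Appel bromination proceeds by SN2 attack of bromide on the primary alkoxyphosphonium ion, so the (E)-alkene geometry is kept and the buffered neutral medium spares the acetal.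

**Step 12**
Reactants: 18 allylic bromide; 19 N-methoxy-N-methylacetamide
Product: 21 (7S,8R) C3 Weinreb amide, via lithium enolate 20 (not isolated)
Conditions: 19, LiN(i-Pr)2, THF, −78 °C; then 18, −78 → −30 °C
Reagents that add atoms: none
Why: SN2 alkylation of the amide enolate by the primary allylic bromide forms the C1–C2 bond and brings in C3 as a Weinreb amide; the enolate is kept cold and in excess because it is thermally labile.

**Step 13**
Reactants: 21 C3 Weinreb amide
Product: 22 (7S,8R) vinyl ketone
Conditions: CH2=CHMgBr, THF, −78 → 0 °C; inverse quench into cold aq. citrate buffer, pH 3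
Reagents that add atoms: vinylmagnesium bromide, C=C[Mg]Br
Why: Weinreb ketone synthesis gives the vinyl ketone on collapse of the chelated adduct, and the acidic inverse quench protonates the liberated N,O-dimethylhydroxylamine so that it does not add to the enone.

**Step 14**
Reactants: 22 vinyl ketone
Product: 23 (3Z,7S,8R) tert-butyldimethylsilyl enol ether acetal
Conditions: t-BuMe2SiH, Pt2[(CH2=CHSiMe2)2O]3 (cat.), toluene, rt → 40 °C
Reagents that add atoms: tert-butyldimethylsilane, C[SiH](C)C(C)(C)C
Why: Platinum-catalysed 1,4-hydrosilylation of the s-cis vinyl ketone delivers hydrogen to the terminal carbon and silicon to oxygen, which should give only the C3=C4 enol silane with (Z) geometry (oxygen and methyl cis), while the 1,1-disubstituted and trisubstituted alkenes react far more slowly.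

**Step 15**
Reactants: 23 enol silane acetal
Product: 24 (7S,8R) 8-O-(4-methoxybenzyl) C9 alcohol with (Z)-enol silane
Conditions: i-Bu2AlH, CH2Cl2, −78 → 0 °C; Rochelle salt
Reagents that add atoms: none
Why: Regioselective reductive opening of the 4-methoxybenzylidene acetal, in which aluminium binds the less hindered O9, the C–O9 bond breaks and hydride adds to the oxocarbenium ion, should leave the 4-methoxybenzyl ether on the hindered O8 and free the C9 alcohol from either acetal epimer without harming the enol silane.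

**Step 16**
Reactants: 24 C9 alcohol
Product: 25 (7S,8R) open-chain 8-(4-methoxybenzyloxy) aldehyde with (E)-alkene and (Z)-enol silane
Conditions: SO3·pyridine, DMSO, i-Pr2NEt, CH2Cl2, −10 → 0 °C
Reagents that add atoms: none
Why: Parikh–Doering oxidation works in a basic, non-aqueous medium in which the acid-labile enol silane survives, and the α-alkoxy aldehyde should keep its C8 configuration if it is used at once.

**Step 17**
Reactants: 25 open-chain aldehyde
Product: 26 (4R,5S,7S,8R,9S,10R)-9-hydroxy-8-(4-methoxybenzyloxy)-trans-eremophil-11-en-3-one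
Conditions: SnCl4 (1.1 equiv), CH2Cl2 (0.005 M), −78 °C; aq. NaHCO3
Reagents that add atoms: none
Why: SnCl4 binds O9 and O8 of the α-alkoxy aldehyde as a five-membered chelate, C10 of the (E)-C5=C10 alkene attacks C9 (ring B, 6-endo, chair) and the developing tertiary C5 cation is taken by C4 of the (Z)-enol silane (ring A, 6-endo, chair), after which the silyl oxocarbenium ion gives its silyl group to chloride and leaves the C3 ketone. The closest known reaction type is the Lewis acid-promoted cation–olefin (Prins-type) polyene cyclisation started at an aldehyde or acetal and ended by a silyl enol ether, combined with chelation-controlled activation of an α-alkoxy aldehyde. At C9 the chelate holds the carbonyl oxygen gauche to the axial O8, so the new hydroxyl is equatorial; at C10 and C5 anti addition across the (E)-alkene in a chair–chair fold gives axial hydrogen and axial methyl (trans ring fusion); at C4 the (Z)-enol silane geometry places the methyl equatorial, cis to the C5 methyl. The fold is fixed by C7, whose isopropenyl group must be equatorial because an axial one would be syn-axial to the C5 methyl, and this puts O8 axial and selects one alkene face. The step needs capture of the C5 cation to outrun proton loss and the isopropenyl group to stay out: the first is secured by the nucleophilic enol silane held in a six-membered chair, the second because the isopropenyl alkene could only close strained four- or five-membered rings.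

**Step 18**
Reactants: 26 bicyclic keto alcohol
Product: 27 (3R,4R,5R,7S,8R,9S,10R)-8-(4-methoxybenzyloxy)eremophil-11-ene-3,9-diol
Conditions: SmI2, H2O, Et3N, THF, 0 °C
Reagents that add atoms: none
Why: Single-electron (ketyl) reduction with samarium diiodide should give the thermodynamically preferred equatorial C3 alcohol (3R), the axial epimer being syn-diaxial to the C5 methyl, whereas hydrides would attack from the open α face and give the axial alcohol and lithium in ammonia would also cleave the O8 ether that must stay until the esters are in place.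

**Step 19**
Reactants: 27 3,9-diol; 28 hex-2-ynoic acid
Product: 29 3,9-bis(hex-2-ynoate) 8-O-(4-methoxybenzyl) ether
Conditions: 28 (2.6 equiv), DCC, DMAP (cat.), CH2Cl2, −10 → 0 °C
Reagents that add atoms: none
Why: Steglich esterification acylates the two free equatorial hydroxyl groups at C3 and C9 while O8 is still protected, and the alkynoic acid is used because a (Z)-enoic acid could isomerise under acyl-transfer catalysis.

**Step 20**
Reactants: 29 bis(hex-2-ynoate)
Product: 30 3,9-bis[(Z)-hex-2-enoate] 8-O-(4-methoxybenzyl) ether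
Conditions: H2 (1 atm), Pd/CaCO3–Pb(OAc)2, quinoline, EtOAc, rt
Reagents that add atoms: none
Why: Lindlar semihydrogenation adds hydrogen syn to both conjugated alkynes and should stop at the (Z)-enoates, with the hindered isopropenyl group and the benzylic ether left alone.

**Step 21**
Reactants: 30 bis[(Z)-hex-2-enoate] ether
Product: 31 (3R,4R,5R,7S,8R,9S,10R)-8-hydroxyeremophil-11-ene-3,9-diyl bis[(2Z)-hex-2-enoate]
Conditions: DDQ, CH2Cl2–pH 7 buffer, 0 °C
Reagents that add atoms: none
Why: Oxidative cleavage of the 4-methoxybenzyl ether with DDQ (hydride abstraction, then hydrolysis of the oxocarbenium ion) frees the axial C8 hydroxyl under neutral conditions that should neither isomerise the (Z)-enoates nor move the C9 acyl group.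

**Compound list**

1 | geraniol | CC(C)=CCC/C(C)=C/CO | starting material
2 | geranyl tert-butyldiphenylsilyl ether | CC(C)=CCC/C(C)=C/CO[Si](c1ccccc1)(c1ccccc1)C(C)(C)C | intermediate
3 | 6,7-epoxide of 2 (racemic) | CC1(C)OC1CC/C(C)=C/CO[Si](c1ccccc1)(c1ccccc1)C(C)(C)C | intermediate
4 | (4E)-6-(tert-butyldiphenylsilyloxy)-4-methylhex-4-enal | O=CCC/C(C)=C/CO[Si](c1ccccc1)(c1ccccc1)C(C)(C)C | intermediate
5 | (4E)-6-(tert-butyldiphenylsilyloxy)-4-methylhex-4-enoic acid | OC(=O)CC/C(C)=C/CO[Si](c1ccccc1)(c1ccccc1)C(C)(C)C | intermediate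
6 | (R)-4-benzyl-1,3-oxazolidin-2-one | O=C1N[C@H](Cc2ccccc2)CO1 | starting material
7 | mixed anhydride of 5 and pivalic acid | CC(C)(C)C(=O)OC(=O)CC/C(C)=C/CO[Si](c1ccccc1)(c1ccccc1)C(C)(C)C | intermediate
8 | (R)-4-benzyl-3-[(4E)-6-(tert-butyldiphenylsilyloxy)-4-methylhex-4-enoyl]-1,3-oxazolidin-2-one | O=C(CC/C(C)=C/CO[Si](c1ccccc1)(c1ccccc1)C(C)(C)C)N1[C@H](Cc2ccccc2)COC1=O | intermediate
9 | (tert-butyldimethylsilyloxy)acetaldehyde | O=CCO[Si](C)(C)C(C)(C)C | starting material
10 | (Z)-dibutylboron enolate of 8 | CCCCB(CCCC)O/C(=C\C/C(C)=C/CO[Si](c1ccccc1)(c1ccccc1)C(C)(C)C)N1[C@H](Cc2ccccc2)COC1=O | intermediate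
11 | (7R,8R) syn-aldol adduct: imide with C7 bearing the (E)-4-(TBDPS-oxy)-2-methylbut-2-enyl chain, C8–OH, C9–OTBS | CC(C)(C)[Si](C)(C)OC[C@H](O)[C@H](C(=O)N1[C@H](Cc2ccccc2)COC1=O)C/C(C)=C/CO[Si](c1ccccc1)(c1ccccc1)C(C)(C)C | intermediate
12 | (2R,4E)-6-(TBDPS-oxy)-2-[(1R)-1-hydroxy-2-(TBS-oxy)ethyl]-N-methoxy-N,4-dimethylhex-4-enamide | CC(C)(C)[Si](C)(C)OC[C@H](O)[C@H](C(=O)N(C)OC)C/C(C)=C/CO[Si](c1ccccc1)(c1ccccc1)C(C)(C)C | intermediate
13 | (2R,4E)-6-(TBDPS-oxy)-2-[(1R)-1,2-dihydroxyethyl]-N-methoxy-N,4-dimethylhex-4-enamide | OC[C@H](O)[C@H](C(=O)N(C)OC)C/C(C)=C/CO[Si](c1ccccc1)(c1ccccc1)C(C)(C)C | intermediate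
14 | (2R,4E)-6-(TBDPS-oxy)-N-methoxy-2-[(4R)-2-(4-methoxyphenyl)-1,3-dioxolan-4-yl]-N,4-dimethylhex-4-enamide (both acetal epimers) | COc1ccc(cc1)C1OC[C@H](O1)[C@H](C(=O)N(C)OC)C/C(C)=C/CO[Si](c1ccccc1)(c1ccccc1)C(C)(C)C | intermediate
15 | (3R,5E)-7-(TBDPS-oxy)-3-[(4R)-2-(4-methoxyphenyl)-1,3-dioxolan-4-yl]-5-methylhept-5-en-2-one | COc1ccc(cc1)C1OC[C@H](O1)[C@H](C(C)=O)C/C(C)=C/CO[Si](c1ccccc1)(c1ccccc1)C(C)(C)C | intermediate
16 | TBDPS ether of (2E,5S)-5-[(4R)-2-(4-methoxyphenyl)-1,3-dioxolan-4-yl]-3,6-dimethylhepta-2,6-dien-1-ol | COc1ccc(cc1)C1OC[C@H](O1)[C@H](C(C)=C)C/C(C)=C/CO[Si](c1ccccc1)(c1ccccc1)C(C)(C)C | intermediate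
17 | (2E,5S)-5-[(4R)-2-(4-methoxyphenyl)-1,3-dioxolan-4-yl]-3,6-dimethylhepta-2,6-dien-1-ol | COc1ccc(cc1)C1OC[C@H](O1)[C@H](C(C)=C)C/C(C)=C/CO | intermediate
18 | (4R)-4-[(3S,5E)-7-bromo-2,5-dimethylhepta-1,5-dien-3-yl]-2-(4-methoxyphenyl)-1,3-dioxolane | COc1ccc(cc1)C1OC[C@H](O1)[C@H](C(C)=C)C/C(C)=C/CBr | intermediate
19 | N-methoxy-N-methylacetamide | CC(=O)N(C)OC | starting material
20 | lithium enolate of 19 | [Li]OC(=C)N(C)OC | intermediate
21 | (4E,7S)-N-methoxy-7-[(4R)-2-(4-methoxyphenyl)-1,3-dioxolan-4-yl]-N,5,8-trimethylnona-4,8-dienamide | COc1ccc(cc1)C1OC[C@H](O1)[C@H](C(C)=C)C/C(C)=C/CCC(=O)N(C)OC | intermediate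
22 | (6E,9S)-9-[(4R)-2-(4-methoxyphenyl)-1,3-dioxolan-4-yl]-7,10-dimethylundeca-1,6,10-trien-3-one | COc1ccc(cc1)C1OC[C@H](O1)[C@H](C(C)=C)C/C(C)=C/CCC(=O)C=C | intermediate
23 | TBS enol ether, (2Z,6E,9S)-9-[(4R)-2-(4-methoxyphenyl)-1,3-dioxolan-4-yl]-7,10-dimethylundeca-2,6,10-trien-3-yl silyl ether | COc1ccc(cc1)C1OC[C@H](O1)[C@H](C(C)=C)C/C(C)=C/CC/C(O[Si](C)(C)C(C)(C)C)=C/C | intermediate
24 | (2R,3S,5E,9Z)-9-(TBS-oxy)-2-(4-methoxybenzyloxy)-5-methyl-3-(prop-1-en-2-yl)undeca-5,9-dien-1-ol | OC[C@H](OCc1ccc(OC)cc1)[C@H](C(C)=C)C/C(C)=C/CC/C(O[Si](C)(C)C(C)(C)C)=C/C | intermediate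
25 | (2R,3S,5E,9Z)-9-(TBS-oxy)-2-(4-methoxybenzyloxy)-5-methyl-3-(prop-1-en-2-yl)undeca-5,9-dienal | O=C[C@H](OCc1ccc(OC)cc1)[C@H](C(C)=C)C/C(C)=C/CC/C(O[Si](C)(C)C(C)(C)C)=C/C | intermediate
26 | (4R,5S,7S,8R,9S,10R)-9-hydroxy-8-(4-methoxybenzyloxy)-trans-eremophil-11-en-3-one | C=C(C)[C@@H]1C[C@]2(C)[C@@H](C)C(=O)CC[C@H]2[C@H](O)[C@@H]1OCc1ccc(OC)cc1 | intermediate
27 | (3R,4R,5R,7S,8R,9S,10R)-8-(4-methoxybenzyloxy)eremophil-11-ene-3,9-diol | C=C(C)[C@@H]1C[C@]2(C)[C@@H](C)[C@H](O)CC[C@H]2[C@H](O)[C@@H]1OCc1ccc(OC)cc1 | intermediate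
28 | hex-2-ynoic acid | CCCC#CC(=O)O | starting material
29 | 3,9-bis(hex-2-ynoate) of 27 | C=C(C)[C@@H]1C[C@]2(C)[C@@H](C)[C@H](OC(=O)C#CCCC)CC[C@H]2[C@H](OC(=O)C#CCCC)[C@@H]1OCc1ccc(OC)cc1 | intermediate
30 | 3,9-bis[(Z)-hex-2-enoate] of 27 | C=C(C)[C@@H]1C[C@]2(C)[C@@H](C)[C@H](OC(=O)/C=C\CCC)CC[C@H]2[C@H](OC(=O)/C=C\CCC)[C@@H]1OCc1ccc(OC)cc1 | intermediate
31 | (3R,4R,5R,7S,8R,9S,10R)-8-hydroxyeremophil-11-ene-3,9-diyl bis[(2Z)-hex-2-enoate] (CNP0420276.1) | C=C(C)[C@@H]1C[C@]2(C)[C@@H](C)[C@H](OC(=O)/C=C\CCC)CC[C@H]2[C@H](OC(=O)/C=C\CCC)[C@@H]1O | target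

**Step count and risks**

Total step count: 21. Longest linear sequence: 21 steps (1 → 31).

Steps most likely to fail:

1. Step 17. The C5 cation may lose a proton, or the enol ether may lose its silyl group, before ring A closes, so that the cascade stops after ring B; incomplete chelation would also erode the C9 configuration.

2. Step 18. Hydrogen delivery to the ketyl may show poor facial selectivity and give the axial C3 alcohol, or conversion may be slow. The fallback sets out from 26. Lithium in liquid ammonia with t-BuOH (−78 °C) should give the equatorial alcohol under thermodynamic control and at the same time cleave the O8 ether, which gives the 3,8,9-triol F1. F1 with 2.2 equiv of 28, DCC and catalytic DMAP at −20 °C should be acylated at the two equatorial hydroxyls (C3, C9); the axial C8 hydroxyl, flanked by the equatorial isopropenyl group and the C9 ester, reacts most slowly, and this gives the 3,9-bis(hex-2-ynoate) with free 8-OH, F2. Lindlar semihydrogenation of F2 as in step 20 comes back to the route at 31.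

3. Step 15. The dioxolane may open the wrong way (ether on O9, free O8–H), or the Lewis-acidic hydride may attack the enol silane. The fallback replaces the reductive opening by stepwise protection and sets out from 22. Aqueous acetic acid in THF hydrolyses the acetal to the 8,9-diol vinyl ketone F3. AcCl and 2,4,6-collidine at −78 °C acetylate the primary hydroxyl to give the 9-acetate F4. 4-Methoxybenzyl trichloroacetimidate with catalytic La(OTf)3 etherifies O8 to give the 9-acetate 8-(4-methoxybenzyl) ether F5. Hydrosilylation as in step 14 gives the (Z)-enol silane 9-acetate F6. i-Bu2AlH at −78 °C removes the acetate, and the fallback comes back to the route at 24.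

**Further compounds**

F1 | step 18 | (3R,4R,5R,7S,8R,9S,10R)-eremophil-11-ene-3,8,9-triol | C=C(C)[C@@H]1C[C@]2(C)[C@@H](C)[C@H](O)CC[C@H]2[C@H](O)[C@@H]1O
F2 | step 18 | 8-hydroxyeremophil-11-ene-3,9-diyl bis(hex-2-ynoate) | C=C(C)[C@@H]1C[C@]2(C)[C@@H](C)[C@H](OC(=O)C#CCCC)CC[C@H]2[C@H](OC(=O)C#CCCC)[C@@H]1O
F3 | step 15 | (6E,9S,10R)-10,11-dihydroxy-7-methyl-9-(prop-1-en-2-yl)undeca-1,6-dien-3-one | OC[C@H](O)[C@H](C(C)=C)C/C(C)=C/CCC(=O)C=C
F4 | step 15 | primary (C9) acetate of F3 | CC(=O)OC[C@H](O)[C@H](C(C)=C)C/C(C)=C/CCC(=O)C=C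
F5 | step 15 | C9 acetate, O8 4-methoxybenzyl ether of F3 | CC(=O)OC[C@H](OCc1ccc(OC)cc1)[C@H](C(C)=C)C/C(C)=C/CCC(=O)C=C
F6 | step 15 | C9 acetate of 24 | CC(=O)OC[C@H](OCc1ccc(OC)cc1)[C@H](C(C)=C)C/C(C)=C/CC/C(O[Si](C)(C)C(C)(C)C)=C/C
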